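**Plan**

- Cuts, in order: five O–Si bonds; C4–Cβ between ring A and the acrylate (directed C–H olefination); C3–C3a (ring contraction); C2–C1' (conjugate arylation of a chromone); the chromone C2 carbon (amide acetal), leading back to 2',3'-dihydroxyacetophenone.
- Enabling feature: C3 of the dihydrobenzofuran carries both the carboxyl carbon and the bond to arene carbon C3a. The ring O1–C2–C3–C3a–C7a is therefore the pyranone ring O1–C2–C3–C4(=O)–C4a–C8a of a flavanone with C4 moved outside, and a shift of C4a from C4 to C3 creates ring, bond and ester in one event.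
- Forward order: pyranone ring (chromone), ring B onto C2, contraction of the pyranone to the dihydrofuran, ester cleavage, attachment of the side chain at C4, desilylation.
- Stereochemistry: C2 comes from a rhodium/chiral diene catalyst, and C3 is relayed from C2 by the anti, invertive 1,2-shift (2,3-trans). The side-chain centre comes from natural (R)-danshensu, and the E alkene from syn insertion followed by syn β-hydride elimination.
- Phenol protection follows the chemistry: benzyl for the basic and organometallic steps, acetyl in the key step so that ring B cannot compete as the migrating group, and triisopropylsilyl (TIPS) for the endgame so that the last step needs neither hydrogen, Lewis acid nor base.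

Key step: step 5

Assumption: the (S,S) enantiomer of 2,5-diphenylbicyclo[2.2.2]octa-2,5-diene is taken to give the 2S flavanone, by analogy with its sense of induction on 2-cyclohexenone; if the sense is reversed on chromones, the antipodal ligand is used.

**Step 1**
Reactants: 1 2',3'-dihydroxyacetophenone
Product: 2 1-[3-(benzyloxy)-2-hydroxyphenyl]ethan-1-one
Conditions: NaH (2.1 equiv), DMF, 0 °C; BnBr (1.0 equiv), 0 °C to rt; aq. HCl quench
Reagents that add atoms: benzyl bromide, BrCc1ccccc1
Why: Williamson etherification of the dianion, in which the 3'-oxide is neither conjugated with the acetyl group nor held in its chelate and is therefore the more nucleophilic oxygen, so one equivalent of benzyl bromide should react there and leave the 2'-OH free for ring closure.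

**Step 2**
Reactants: 2 1-[3-(benzyloxy)-2-hydroxyphenyl]ethan-1-one
Product: 4 8-(benzyloxy)-4H-chromen-4-one, via enaminone 3 (not isolated)
Conditions: Me2NCH(OMe)2 (1.5 equiv), toluene, 100 °C; evaporate; conc. HCl, CH2Cl2, rt
Reagents that add atoms: N,N-dimethylformamide dimethyl acetal, COC(OC)N(C)C
Why: Condensation of the methyl ketone with the amide acetal to the enaminone, followed by acid-induced addition of the 2'-OH and loss of dimethylamine, is the standard chromone synthesis from 2'-hydroxyacetophenones, and the benzyl ether tolerates both stages.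

**Step 3**
Reactants: 4 8-(benzyloxy)-4H-chromen-4-one; 5 3,4-bis(benzyloxy)phenylboronic acid
Product: 6 (2S)-8-(benzyloxy)-2-[3,4-bis(benzyloxy)phenyl]chroman-4-one
Conditions: 5 (2 equiv), [RhCl(C2H4)2]2 (2.5 mol %), (1S,4S)-2,5-diphenylbicyclo[2.2.2]octa-2,5-diene (5.5 mol %), KOH (10 mol %), toluene/H2O 10:1, 40 °C
Reagents that add atoms: none
Why: Hayashi–Miyaura asymmetric 1,4-addition, in which the aryl complex of monovalent rhodium formed by transmetalation inserts the C2=C3 bond of the chromone on the face left open by the C2-symmetric diene and so sets C2 as S, while the almost base-free two-phase medium should hold back retro-oxa-Michael opening of the product and a second, 1,2-type addition.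

**Step 4**
Reactants: 6 (2S)-8-(benzyloxy)-2-[3,4-bis(benzyloxy)phenyl]chroman-4-one
Product: 8 (2S)-8-acetoxy-2-(3,4-diacetoxyphenyl)chroman-4-one, via triphenol 7 (not isolated)
Conditions: H2 (1 atm), 10 % Pd/C, EtOAc, rt; filter under Ar; Ac2O, pyridine, 0 °C
Reagents that add atoms: acetic anhydride, CC(=O)OC(C)=O
Why: Hydrogenolysis of aryl benzyl ethers over Pd/C is faster than attack on the aryl ketone or on the cyclic benzylic C2–O1 bond of flavanones, and immediate O-acetylation of the crude triphenol in cold pyridine caps the 4'-OH before it can drive opening to the chalcone, so C2 should keep its configuration.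

**Step 5**
Reactants: 8 (2S)-8-acetoxy-2-(3,4-diacetoxyphenyl)chroman-4-one
Product: 11 methyl (2S,3S)-7-acetoxy-2-(3,4-diacetoxyphenyl)-2,3-dihydro-1-benzofuran-3-carboxylate, via enol ether 9 (not isolated), via iodanyl ketal 10 (not isolated)
Conditions: HC(OMe)3 (solvent), conc. H2SO4 (0.5 equiv), 0 °C, dark; PhI(OAc)2 (1.2 equiv), 0 to 10 °C; aq. NaHCO3
Reagents that add atoms: trimethyl orthoformate, COC(OC)OC (OMe groups of 9, 10 and 11); (diacetoxyiodo)benzene, CC(=O)OI(OC(C)=O)c1ccccc1 (iodanyl group of 10 only, no atom in 11)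
Why: Under acid catalysis trimethyl orthoformate dehydrates and O-methylates the C4 carbonyl group of 8 to the 4-methoxy-2H-chromene 9, the electrophilic trivalent iodine of PhI(OAc)2 bonds to C3 on the face remote from the 2-aryl group, and methanol caps C4 to give the 2,3-trans iodanyl ketal 10. In the diequatorial chair of 10 the C3–I bond lies antiperiplanar to the ring bond C4–C4a, so arene carbon C4a moves from C4 to C3 through a bridged, phenonium-like transition state while iodobenzene departs, and the dimethoxycarbenium ion left at C4 gives up one methyl group to acetate and becomes the exocyclic CO2Me. The closest known reaction type is this very one, the oxidative ring contraction of flavanones and 1-tetralones with aryl-λ3-iodanes or Tl(NO3)3 in trimethyl orthoformate, which furnishes methyl trans-2-aryl-2,3-dihydrobenzofuran-3-carboxylates and leaves C2 untouched. The dihydrofuran ring O1–C2–C3–C3a–C7a closes by ring contraction, that is by a 1,2-aryl shift in which the ipso carbon attacks C3 in a formal 3-exo-tet manner and the C4–C4a bond then breaks, not by attack of a heteroatom. The new stereocentre C3 is under substrate control by C2, since displacement of iodine with inversion in the trans adduct keeps H-3 on the side of the aryl group and places the ester on the opposite side, hence 2,3-trans and (2S,3S), which is also the more stable epimer. The step needs migration of C4a in preference to migration of ring B carbon C1' from C2 (open to the diaxial conformer of 10 and leading to the isoflavone), to loss of H-2 (flavone) and to acid-induced opening to the chalcone (racemisation); C4a is activated by the ortho ring oxygen O1 and pushed by two ketal oxygens (the 8-oxygen is meta to C4a and only a spectator), the acetoxy groups take the para donor away from ring B and make C2–O1 ionisation harder, and low temperature with little acid spares the acetates.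

**Step 6**
Reactants: 11 methyl (2S,3S)-7-acetoxy-2-(3,4-diacetoxyphenyl)-2,3-dihydro-1-benzofuran-3-carboxylate
Product: 13 methyl (2S,3S)-7-[(triisopropylsilyl)oxy]-2-{3,4-bis[(triisopropylsilyl)oxy]phenyl}-2,3-dihydro-1-benzofuran-3-carboxylate, via triphenol ester 12 (not isolated)
Conditions: HCl (1.25 M in MeOH), 0 °C to rt, Ar; evaporate; TIPSCl (4 equiv), imidazole (8 equiv), DMF, rt to 40 °C
Reagents that add atoms: chlorotriisopropylsilane, CC(C)[Si](Cl)(C(C)C)C(C)C
Why: Acid-catalysed transesterification removes the aryl acetates while the C3 ester, already a methyl ester, stays as it is and no base is present that could trigger E1cB opening of the dihydrofuran, and silylation of phenols with a silyl chloride and imidazole is routine, so neither stage touches C2 or C3.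

**Step 7**
Reactants: 13 methyl (2S,3S)-7-[(triisopropylsilyl)oxy]-2-{3,4-bis[(triisopropylsilyl)oxy]phenyl}-2,3-dihydro-1-benzofuran-3-carboxylate
Product: 15 (2S,3S)-7-[(triisopropylsilyl)oxy]-2-{3,4-bis[(triisopropylsilyl)oxy]phenyl}-2,3-dihydro-1-benzofuran-3-carboxylic acid, via stannyl ester 14 (not isolated)
Conditions: Me3SnOH (8 equiv), ClCH2CH2Cl, 80 °C; wash with 0.5 M HCl
Reagents that add atoms: trimethyltin hydroxide, C[Sn](C)(C)O
Why: Me3SnOH ester cleavage delivers hydroxide to the tin-activated carbonyl group under essentially neutral conditions, a method established for epimerisable esters including trans-2-aryl-2,3-dihydrobenzofuran-3-carboxylates, so neither deprotonation at C3 (epimerisation, β-elimination of the O1 phenoxide) nor loss of the hindered aryl silyl ethers is expected.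

**Step 8**
Reactants: 16 sodium (R)-3-(3,4-dihydroxyphenyl)lactate (sodium danshensu)
Product: 17 methyl (2R)-3-(3,4-dihydroxyphenyl)-2-hydroxypropanoate
Conditions: HCl (1.25 M in MeOH, 3 equiv), 50 °C, Ar
Reagents that add atoms: methanol, CO
Why: Fischer esterification of an α-hydroxy acid, in which no bond to the stereocentre is broken and the catechol is stable in the acidic medium.

**Step 9**
Reactants: 17 methyl (2R)-3-(3,4-dihydroxyphenyl)-2-hydroxypropanoate
Product: 18 methyl (2R)-3-{3,4-bis[(triisopropylsilyl)oxy]phenyl}-2-hydroxypropanoate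
Conditions: TIPSCl (2.3 equiv), imidazole (5 equiv), DMF, 0 °C to rt
Reagents that add atoms: chlorotriisopropylsilane, CC(C)[Si](Cl)(C(C)C)C(C)C
Why: Phenols are silylated by TIPSCl/imidazole at room temperature whereas a secondary alcohol deactivated by the neighbouring ester needs the silyl triflate or forcing conditions, so chemoselective O-silylation of the catechol is expected.

**Step 10**
Reactants: 18 methyl (2R)-3-{3,4-bis[(triisopropylsilyl)oxy]phenyl}-2-hydroxypropanoate
Product: 19 methyl (2R)-2-(acryloyloxy)-3-{3,4-bis[(triisopropylsilyl)oxy]phenyl}propanoate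
Conditions: acryloyl chloride (1.3 equiv), Et3N (1.6 equiv), CH2Cl2, −20 to 0 °C
Reagents that add atoms: acryloyl chloride, C=CC(=O)Cl
Why: O-acylation of a secondary alcohol with an acid chloride and a tertiary amine leaves the C–O bond of the stereocentre intact, and at low temperature the α-acyloxy ester is not deprotonated, so the R configuration is retained.

**Step 11**
Reactants: 15 (2S,3S)-7-[(triisopropylsilyl)oxy]-2-{3,4-bis[(triisopropylsilyl)oxy]phenyl}-2,3-dihydro-1-benzofuran-3-carboxylic acid; 19 methyl (2R)-2-(acryloyloxy)-3-{3,4-bis[(triisopropylsilyl)oxy]phenyl}propanoate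
Product: 20 (2S,3S)-4-[(1E)-3-{[(2R)-1-methoxy-1-oxo-3-{3,4-bis[(triisopropylsilyl)oxy]phenyl}propan-2-yl]oxy}-3-oxoprop-1-en-1-yl]-7-[(triisopropylsilyl)oxy]-2-{3,4-bis[(triisopropylsilyl)oxy]phenyl}-2,3-dihydro-1-benzofuran-3-carboxylic acid
Conditions: Pd(OAc)2 (10 mol %), Ac-Ile-OH (20 mol %), KHCO3 (2 equiv), O2 (1 atm), t-AmOH, 85 °C; dilute HCl work-up
Reagents that add atoms: none
Why: Carboxylate-directed Fujiwara–Moritani (oxidative Heck) olefination of a phenylacetic-acid-type substrate with divalent palladium and a mono-N-protected amino acid ligand, in which the C3 carboxylate steers C–H palladation to its only free ortho position C4, syn insertion of the acrylate and syn β-hydride elimination give the E alkene, O2 reoxidises zerovalent palladium, and the reaction type is established on this ring system with ether-protected phenols.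

**Step 12**
Reactants: 20 the penta-TIPS ether of the target (full name in step 11)
Product: 21 (2S,3S)-2-(3,4-dihydroxyphenyl)-4-[(1E)-3-{[(2R)-3-(3,4-dihydroxyphenyl)-1-methoxy-1-oxopropan-2-yl]oxy}-3-oxoprop-1-en-1-yl]-7-hydroxy-2,3-dihydro-1-benzofuran-3-carboxylic acid (CNP0120702.1)
Conditions: Bu4NF (6 equiv), AcOH (7 equiv), THF, 0 °C, Ar; dilute HCl; reversed-phase chromatography
Reagents that add atoms: none
Why: Fluoride-induced cleavage of aryl silyl ethers is fast because phenoxide is a good leaving group, and the acetic acid buffer keeps the medium near neutral, so the two esters, the E alkene, the C3 acid and the benzylic C2–O1 bond, which together rule out hydrogenolysis, strong Lewis acids and base, should survive.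

**Compound list**

1 | 2',3'-dihydroxyacetophenone | CC(=O)c1cccc(O)c1O | starting material
2 | 1-[3-(benzyloxy)-2-hydroxyphenyl]ethan-1-one | CC(=O)c1cccc(OCc2ccccc2)c1O | intermediate
3 | (E)-1-[3-(benzyloxy)-2-hydroxyphenyl]-3-(dimethylamino)prop-2-en-1-one | CN(C)/C=C/C(=O)c1cccc(OCc2ccccc2)c1O | intermediate
4 | 8-(benzyloxy)-4H-chromen-4-one | O=c1ccoc2c(OCc3ccccc3)cccc12 | intermediate
5 | 3,4-bis(benzyloxy)phenylboronic acid | OB(O)c1ccc(OCc2ccccc2)c(OCc2ccccc2)c1 | starting material
6 | (2S)-8-(benzyloxy)-2-[3,4-bis(benzyloxy)phenyl]chroman-4-one | c1ccc(OCc3ccccc3)c2c1C(=O)C[C@@H](c1ccc(OCc3ccccc3)c(OCc3ccccc3)c1)O2 | intermediate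
7 | (2S)-8-hydroxy-2-(3,4-dihydroxyphenyl)chroman-4-one | c1ccc(O)c2c1C(=O)C[C@@H](c1ccc(O)c(O)c1)O2 | intermediate
8 | (2S)-8-acetoxy-2-(3,4-diacetoxyphenyl)chroman-4-one | c1ccc(OC(C)=O)c2c1C(=O)C[C@@H](c1ccc(OC(C)=O)c(OC(C)=O)c1)O2 | intermediate
9 | (2S)-8-acetoxy-2-(3,4-diacetoxyphenyl)-4-methoxy-2H-chromene | c1ccc(OC(C)=O)c2c1C(OC)=C[C@@H](c1ccc(OC(C)=O)c(OC(C)=O)c1)O2 | intermediate
10 | (2R,3R)-8-acetoxy-3-[acetoxy(phenyl)-λ3-iodanyl]-2-(3,4-diacetoxyphenyl)-4,4-dimethoxychromane (2,3-trans; C2 unchanged in space, descriptor altered by CIP ranking only) | c1ccc(OC(C)=O)c2c1C(OC)(OC)[C@H](I(OC(C)=O)c1ccccc1)[C@@H](c1ccc(OC(C)=O)c(OC(C)=O)c1)O2 | intermediate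
11 | methyl (2S,3S)-7-acetoxy-2-(3,4-diacetoxyphenyl)-2,3-dihydro-1-benzofuran-3-carboxylate | c1ccc(OC(C)=O)c2c1[C@H](C(=O)OC)[C@@H](c1ccc(OC(C)=O)c(OC(C)=O)c1)O2 | intermediate
12 | methyl (2S,3S)-7-hydroxy-2-(3,4-dihydroxyphenyl)-2,3-dihydro-1-benzofuran-3-carboxylate | c1ccc(O)c2c1[C@H](C(=O)OC)[C@@H](c1ccc(O)c(O)c1)O2 | intermediate
13 | methyl (2S,3S)-7-[(triisopropylsilyl)oxy]-2-{3,4-bis[(triisopropylsilyl)oxy]phenyl}-2,3-dihydro-1-benzofuran-3-carboxylate | c1ccc(O[Si](C(C)C)(C(C)C)C(C)C)c2c1[C@H](C(=O)OC)[C@@H](c1ccc(O[Si](C(C)C)(C(C)C)C(C)C)c(O[Si](C(C)C)(C(C)C)C(C)C)c1)O2 | intermediate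
14 | trimethylstannyl (2S,3S)-7-[(triisopropylsilyl)oxy]-2-{3,4-bis[(triisopropylsilyl)oxy]phenyl}-2,3-dihydro-1-benzofuran-3-carboxylate | c1ccc(O[Si](C(C)C)(C(C)C)C(C)C)c2c1[C@H](C(=O)O[Sn](C)(C)C)[C@@H](c1ccc(O[Si](C(C)C)(C(C)C)C(C)C)c(O[Si](C(C)C)(C(C)C)C(C)C)c1)O2 | intermediate
15 | (2S,3S)-7-[(triisopropylsilyl)oxy]-2-{3,4-bis[(triisopropylsilyl)oxy]phenyl}-2,3-dihydro-1-benzofuran-3-carboxylic acid | c1ccc(O[Si](C(C)C)(C(C)C)C(C)C)c2c1[C@H](C(=O)O)[C@@H](c1ccc(O[Si](C(C)C)(C(C)C)C(C)C)c(O[Si](C(C)C)(C(C)C)C(C)C)c1)O2 | intermediate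
16 | sodium (R)-3-(3,4-dihydroxyphenyl)lactate | [Na+].[O-]C(=O)[C@@H](Cc1ccc(O)c(O)c1)O | starting material
17 | methyl (2R)-3-(3,4-dihydroxyphenyl)-2-hydroxypropanoate | COC(=O)[C@@H](Cc1ccc(O)c(O)c1)O | intermediate
18 | methyl (2R)-3-{3,4-bis[(triisopropylsilyl)oxy]phenyl}-2-hydroxypropanoate | COC(=O)[C@@H](Cc1ccc(O[Si](C(C)C)(C(C)C)C(C)C)c(O[Si](C(C)C)(C(C)C)C(C)C)c1)O | intermediate
19 | methyl (2R)-2-(acryloyloxy)-3-{3,4-bis[(triisopropylsilyl)oxy]phenyl}propanoate | COC(=O)[C@@H](Cc1ccc(O[Si](C(C)C)(C(C)C)C(C)C)c(O[Si](C(C)C)(C(C)C)C(C)C)c1)OC(=O)C=C | intermediate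
20 | penta-TIPS ether of the target, (2S,3S,2'R,E), free C3 acid (full name in step 11) | COC(=O)[C@@H](Cc1ccc(O[Si](C(C)C)(C(C)C)C(C)C)c(O[Si](C(C)C)(C(C)C)C(C)C)c1)OC(=O)/C=C/c1ccc(O[Si](C(C)C)(C(C)C)C(C)C)c2c1[C@H](C(=O)O)[C@@H](c1ccc(O[Si](C(C)C)(C(C)C)C(C)C)c(O[Si](C(C)C)(C(C)C)C(C)C)c1)O2 | intermediate
21 | CNP0120702.1 (full name in step 12) | COC(=O)[C@@H](Cc1ccc(O)c(O)c1)OC(=O)/C=C/c1ccc(O)c2c1[C@H](C(=O)O)[C@@H](c1ccc(O)c(O)c1)O2 | target

**Step count**

Total step count: 12. Steps 2, 4 and 6 are two-stage operations without isolation of the intermediate.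
Longest linear sequence: 9 steps (1 to 7, 11, 12) from 1. The side-chain branch has 3 steps (8 to 10).

**Steps most likely to fail**

**Step 5.**
- What may go wrong: the iodanyl ketal may collapse along the wrong channel. The possibilities are a shift of ring B carbon C1' towards the isoflavone skeleton, loss of H-2 towards the flavone, and methoxy substitution at C3.
- The acid may also methanolyse the aryl acetates, after which the iodane would oxidise the freed phenols.
- Slow enol ether formation may leave time for opening to the chalcone, with erosion of the configuration at C2.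
- Fallback: activation of C3 and the 1,2-shift are separated, and no oxidant is present during the rearrangement. Setting out from 8, bromination with PhNMe3Br3 in THF at 0 °C should give the equatorial bromide (2R,3R)-8-acetoxy-3-bromo-2-(3,4-diacetoxyphenyl)chroman-4-one F1. Ketalisation with HC(OMe)3 and TsOH in MeOH should then give (2R,3R)-8-acetoxy-3-bromo-2-(3,4-diacetoxyphenyl)-4,4-dimethoxychromane F2. AgBF4 in CH2Cl2/MeOH at 0 °C abstracts bromide while C4a migrates from C4 to C3. This is the silver- or zinc-assisted rearrangement of α-halo aryl ketals to 2-arylalkanoic esters, with the same antiperiplanar geometry and the same inversion at C3. The route is rejoined at 11.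

**Step 11.**
- What may go wrong: hot bicarbonate together with the water formed may strip aryl silyl groups. The liberated catechols would then be oxidised and would bind palladium, so turnover stops. The bulk of the silyl groups may also slow the reaction relative to small ether groups.
- Fallback: the endgame is moved to acetal protection, which is inert to base and closest in size to simple alkyl ethers, and it ends with an acid instead of a fluoride deprotection.
- Setting out from 12, MOMCl and iPr2NEt in CH2Cl2 give methyl (2S,3S)-7-(methoxymethoxy)-2-[3,4-bis(methoxymethoxy)phenyl]-2,3-dihydro-1-benzofuran-3-carboxylate F3. Me3SnOH in ClCH2CH2Cl then gives (2S,3S)-7-(methoxymethoxy)-2-[3,4-bis(methoxymethoxy)phenyl]-2,3-dihydro-1-benzofuran-3-carboxylic acid F4.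
- Setting out from 17, MOMCl and K2CO3 in acetone (phenol-selective) give methyl (2R)-3-[3,4-bis(methoxymethoxy)phenyl]-2-hydroxypropanoate F5. Acryloyl chloride and Et3N give methyl (2R)-2-(acryloyloxy)-3-[3,4-bis(methoxymethoxy)phenyl]propanoate F6.
- Olefination of F4 with F6 under Pd(OAc)2, Ac-Ile-OH, KHCO3 and O2 gives the penta-MOM ether of the target F7. CF3CO2H in CH2Cl2 at 0 °C followed by aqueous work-up removes the five acetals, and the route is rejoined at 21.

**Step 3.**
- What may go wrong: the vinylogous ester may insert slowly, so protodeboronation consumes the boronic acid. The enolate stage may open to the chalcone, which recloses without facial control. The 8-substituent may also lower the facial selectivity.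
- Fallback: catalytic arylation is replaced by construction of the racemate and a kinetic resolution.
- Setting out from 2, Claisen–Schmidt condensation with commercial 3,4-bis(benzyloxy)benzaldehyde (KOH, EtOH) gives (E)-1-[3-(benzyloxy)-2-hydroxyphenyl]-3-[3,4-bis(benzyloxy)phenyl]prop-2-en-1-one F8. Oxa-Michael cyclisation (NaOAc, EtOH, reflux) gives racemic 8-(benzyloxy)-2-[3,4-bis(benzyloxy)phenyl]chroman-4-one F9.
- Noyori-type asymmetric transfer hydrogenation with Cp*RhCl[(R,R)-TsDPEN] and HCO2H/Et3N in EtOAc, stopped near half conversion, reduces the 2R ketone to (2R,4R)-8-(benzyloxy)-2-[3,4-bis(benzyloxy)phenyl]chroman-4-ol F10. The 2S ketone is left behind and is separated by chromatography, and the route is rejoined at 6.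

**Further compounds**

F1 | step 5 | (2R,3R)-8-acetoxy-3-bromo-2-(3,4-diacetoxyphenyl)chroman-4-one (2,3-trans) | c1ccc(OC(C)=O)c2c1C(=O)[C@H](Br)[C@@H](c1ccc(OC(C)=O)c(OC(C)=O)c1)O2
F2 | step 5 | (2R,3R)-8-acetoxy-3-bromo-2-(3,4-diacetoxyphenyl)-4,4-dimethoxychromane (2,3-trans) | c1ccc(OC(C)=O)c2c1C(OC)(OC)[C@H](Br)[C@@H](c1ccc(OC(C)=O)c(OC(C)=O)c1)O2
F3 | step 11 | methyl (2S,3S)-7-(methoxymethoxy)-2-[3,4-bis(methoxymethoxy)phenyl]-2,3-dihydro-1-benzofuran-3-carboxylate | c1ccc(OCOC)c2c1[C@H](C(=O)OC)[C@@H](c1ccc(OCOC)c(OCOC)c1)O2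
F4 | step 11 | (2S,3S)-7-(methoxymethoxy)-2-[3,4-bis(methoxymethoxy)phenyl]-2,3-dihydro-1-benzofuran-3-carboxylic acid | c1ccc(OCOC)c2c1[C@H](C(=O)O)[C@@H](c1ccc(OCOC)c(OCOC)c1)O2
F5 | step 11 | methyl (2R)-3-[3,4-bis(methoxymethoxy)phenyl]-2-hydroxypropanoate | COC(=O)[C@@H](Cc1ccc(OCOC)c(OCOC)c1)O
F6 | step 11 | methyl (2R)-2-(acryloyloxy)-3-[3,4-bis(methoxymethoxy)phenyl]propanoate | COC(=O)[C@@H](Cc1ccc(OCOC)c(OCOC)c1)OC(=O)C=C
F7 | step 11 | penta-MOM ether of the target, (2S,3S,2'R,E), free C3 acid | COC(=O)[C@@H](Cc1ccc(OCOC)c(OCOC)c1)OC(=O)/C=C/c1ccc(OCOC)c2c1[C@H](C(=O)O)[C@@H](c1ccc(OCOC)c(OCOC)c1)O2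
F8 | step 3 | (E)-1-[3-(benzyloxy)-2-hydroxyphenyl]-3-[3,4-bis(benzyloxy)phenyl]prop-2-en-1-one | O=C(/C=C/c1ccc(OCc2ccccc2)c(OCc2ccccc2)c1)c1cccc(OCc2ccccc2)c1O
F9 | step 3 | racemic 8-(benzyloxy)-2-[3,4-bis(benzyloxy)phenyl]chroman-4-one | c1ccc(OCc3ccccc3)c2c1C(=O)CC(c1ccc(OCc3ccccc3)c(OCc3ccccc3)c1)O2
F10 | step 3 | (2R,4R)-8-(benzyloxy)-2-[3,4-bis(benzyloxy)phenyl]chroman-4-ol (2,4-cis) | c1ccc(OCc3ccccc3)c2c1[C@H](O)C[C@H](c1ccc(OCc3ccccc3)c(OCc3ccccc3)c1)O2
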